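**Retrosynthetic overview**
1. The epoxide goes on last, by peracid attack on the strained E C4=C5 alkene of the complete enone.
2. The C12–C13 bond joins the bicyclic core aldehyde and a chiral propargylic alcohol acetate by rhodium-catalysed aldehyde C–H activation and alkyne hydroacylation (key step).
3. The nine-membered ring is the second ring: closed at C7–C8 by acylation of an α-sulfonyl carbanion, after a Pd-catalysed Negishi coupling (C3–C4) of a cyclobutanone with a vinyl iodide.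
4. The cyclobutane is the first ring: auxiliary-controlled keteniminium [2+2] cycloaddition to an E trisubstituted alkene; C9 is set later by equilibration of the ring ketone.
5. Building blocks: 5-bromo-2-methylpent-2-ene, acetyl chloride, pent-3-yn-1-ol, (R)-2-methylglycidol.

Assumption: caryophyllane numbering is used for the core (C1/C9 ring fusion, C4=C5 alkene, C8 exocyclic carbon, C11 quaternary carbon bearing C12); the facial sense of the auxiliary in step 4 is taken by analogy, and its equally available antipode is used if the mirror-image cyclobutanone forms.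

**Route**

Step 1
Reactants: 1 5-bromo-2-methylpent-2-ene
Product: 2 (2E)-5-bromo-2-methylpent-2-en-1-ol
Conditions: SeO2 (0.5 equiv), t-BuOOH (2 equiv), CH2Cl2, 0 to 23 °C
Reagents that add atoms: tert-butyl hydroperoxide, CC(C)(C)OO
Why: Selenium dioxide allylic oxidation (ene reaction then [2,3]-sigmatropic shift) attacks the E methyl group, so the CH2OH ends trans to the bromoethyl chain and the remaining methyl cis to it.

Step 2
Reactants: 2 (2E)-5-bromo-2-methylpent-2-en-1-ol
Product: 3 {[(2E)-5-bromo-2-methylpent-2-en-1-yl]oxy}(tert-butyl)diphenylsilane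
Conditions: t-BuPh2SiCl, imidazole, CH2Cl2, 23 °C
Reagents that add atoms: tert-butyl(chloro)diphenylsilane, CC(C)(C)[Si](Cl)(c1ccccc1)c1ccccc1
Why: Silylation of the primary alcohol gives an ether that withstands triflic anhydride, zinc, ylides and amide bases.

Step 3
Reactants: 4 acetyl chloride; 5 (2R,5R)-2,5-dimethylpyrrolidine
Product: 6 1-[(2R,5R)-2,5-dimethylpyrrolidin-1-yl]ethan-1-one
Conditions: Et3N, CH2Cl2, 0 °C
Reagents that add atoms: none
Why: N-acylation gives the tertiary acetamide that is the keteniminium precursor.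

Step 4
Reactants: 3 {[(2E)-5-bromo-2-methylpent-2-en-1-yl]oxy}(tert-butyl)diphenylsilane; 6 1-[(2R,5R)-2,5-dimethylpyrrolidin-1-yl]ethan-1-one
Product: 9 (2S,3R)-2-(2-bromoethyl)-3-({[tert-butyl(diphenyl)silyl]oxy}methyl)-3-methylcyclobutan-1-one, via keteniminium triflate 7 (not isolated), via cyclobutaniminium triflate 8 (not isolated)
Conditions: Tf2O, 2,6-di-tert-butyl-4-methylpyridine, ClCH2CH2Cl, −20 °C; 3, 80 °C; then H2O, 23 °C
Reagents that add atoms: water, O
Why: Keteniminium–alkene [2+2] cycloaddition: the iminium carbon bonds to the less substituted alkene carbon (C1) and the CH2 to C11, suprafacial addition turns the E geometry into the cis relation of the C11 methyl and the C1 chain, and the twofold-symmetric pyrrolidine selects the alkene face, which sets C1 and C11.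

Step 5
Reactants: 10 pent-3-yn-1-ol
Product: 11 pent-3-yn-1-yl 4-methylbenzenesulfonate
Conditions: TsCl, pyridine, CH2Cl2, 0 °C
Reagents that add atoms: 4-methylbenzenesulfonyl chloride, Cc1ccc(cc1)S(=O)(=O)Cl
Why: Sulfonylation turns the primary alcohol into a leaving group.

Step 6
Reactants: 11 pent-3-yn-1-yl 4-methylbenzenesulfonate
Product: 12 (pent-3-yn-1-ylsulfonyl)benzene
Conditions: PhSO2Na, Bu4NI (cat.), DMF, 60 °C
Reagents that add atoms: sodium benzenesulfinate, [Na+].[O-]S(=O)c1ccccc1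
Why: SN2 S-alkylation of the sulfinate installs the sulfone that later acidifies C7.

Step 7
Reactants: 12 (pent-3-yn-1-ylsulfonyl)benzene
Product: 14 {[(3E)-4-iodopent-3-en-1-yl]sulfonyl}benzene, via alkenylzirconocene chloride 13 (not isolated)
Conditions: Cp2Zr(H)Cl (2.5 equiv), THF, 50 °C; then I2, 0 °C
Reagents that add atoms: iodine, [I][I]
Why: Hydrozirconation is a syn addition and excess Cp2Zr(H)Cl equilibrates zirconium to the less hindered methyl-bearing carbon; iodinolysis with retention gives the E 2-iodoalkene.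

Step 8
Reactants: 9 (2S,3R)-2-(2-bromoethyl)-3-({[tert-butyl(diphenyl)silyl]oxy}methyl)-3-methylcyclobutan-1-one; 14 {[(3E)-4-iodopent-3-en-1-yl]sulfonyl}benzene
Product: 16 (2S,3R)-3-({[tert-butyl(diphenyl)silyl]oxy}methyl)-3-methyl-2-[(3E)-3-methyl-6-(phenylsulfonyl)hex-3-en-1-yl]cyclobutan-1-one, via alkylzinc bromide 15 (not isolated)
Conditions: Zn, LiCl, THF, 50 °C; then 14, Pd(PPh3)4 (5 mol%), 40 °C
Reagents that add atoms: none
Why: Zinc insertion into the primary C–Br bond and Negishi sp3–sp2 coupling with retention at the alkene form C3–C4 and fix the E C4=C5 geometry; the neutral conditions leave the ketone α-centre C1 alone.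

Step 9
Reactants: 16 (2S,3R)-3-({[tert-butyl(diphenyl)silyl]oxy}methyl)-3-methyl-2-[(3E)-3-methyl-6-(phenylsulfonyl)hex-3-en-1-yl]cyclobutan-1-one
Product: 17 tert-butyl({(1R,2S)-3-(methoxymethylidene)-1-methyl-2-[(3E)-3-methyl-6-(phenylsulfonyl)hex-3-en-1-yl]cyclobutyl}methoxy)diphenylsilane (enol ether E/Z mixture)
Conditions: [Ph3PCH2OMe]Cl, KN(SiMe3)2, THF, −78 to 0 °C
Reagents that add atoms: (methoxymethyl)triphenylphosphonium chloride, COC[P+](c1ccccc1)(c1ccccc1)c1ccccc1.[Cl-]
Why: Wittig methoxymethylenation is fast at the strained ketone, adds C8, and removes the carbonyl so that C1 can no longer epimerise.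

Step 10
Reactants: 17 tert-butyl({(1R,2S)-3-(methoxymethylidene)-1-methyl-2-[(3E)-3-methyl-6-(phenylsulfonyl)hex-3-en-1-yl]cyclobutyl}methoxy)diphenylsilane
Product: 18 methyl (2R,3R)-3-({[tert-butyl(diphenyl)silyl]oxy}methyl)-3-methyl-2-[(3E)-3-methyl-6-(phenylsulfonyl)hex-3-en-1-yl]cyclobutane-1-carboxylate (both C9 epimers)
Conditions: [C5H5NH][CrO3Cl], CH2Cl2, 23 °C
Reagents that add atoms: pyridinium chlorochromate, [O-][Cr](=O)(=O)Cl.c1cc[nH+]cc1
Why: Chlorochromate oxidation of an enol ether to the ester (attack at the enol ether, then 1,2-hydride shift) brings C8 to the ester level; C9 forms unselectively and is corrected in step 12.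

Step 11
Reactants: 18 methyl (2R,3R)-3-({[tert-butyl(diphenyl)silyl]oxy}methyl)-3-methyl-2-[(3E)-3-methyl-6-(phenylsulfonyl)hex-3-en-1-yl]cyclobutane-1-carboxylate
Product: 20 (1R,4E,11R)-11-({[tert-butyl(diphenyl)silyl]oxy}methyl)-4,11-dimethyl-7-(phenylsulfonyl)bicyclo[7.2.0]undec-4-en-8-one (C7 and C9 epimers), via lithiated sulfone 19 (not isolated)
Conditions: LiN(iPr)2 (2.5 equiv), THF (0.005 M), −78 to 0 °C; AcOH
Reagents that add atoms: none
Why: Intramolecular Claisen-type acylation of the α-sulfonyl carbanion by the ester under high dilution, a ring closure of the type used for medium-ring ketones of the caryophyllene family, closes the nine-membered ring at C7–C8 and is driven by the doubly stabilised β-keto sulfone anion.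

Step 12
Reactants: 20 (1R,4E,11R)-11-({[tert-butyl(diphenyl)silyl]oxy}methyl)-4,11-dimethyl-7-(phenylsulfonyl)bicyclo[7.2.0]undec-4-en-8-one
Product: 21 (1R,4E,9S,11R)-11-({[tert-butyl(diphenyl)silyl]oxy}methyl)-4,11-dimethylbicyclo[7.2.0]undec-4-en-8-one
Conditions: SmI2 (2.5 equiv), THF/MeOH, −78 °C; then NaOMe (0.2 equiv), MeOH, 23 °C
Reagents that add atoms: none
Why: Samarium diiodide cleaves the C–S bond of the α-sulfonyl ketone by electron transfer, and methoxide then equilibrates C9 through the enolate to the more stable trans ring fusion, which sets C9 as S.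

Step 13
Reactants: 21 (1R,4E,9S,11R)-11-({[tert-butyl(diphenyl)silyl]oxy}methyl)-4,11-dimethylbicyclo[7.2.0]undec-4-en-8-one
Product: 22 tert-butyl{[(1R,4E,9S,11R)-4,11-dimethyl-8-methylidenebicyclo[7.2.0]undec-4-en-11-yl]methoxy}diphenylsilane
Conditions: [Ph3PCH3]Br, KOtBu, THF, 0 to 50 °C
Reagents that add atoms: methyltriphenylphosphonium bromide, C[P+](c1ccccc1)(c1ccccc1)c1ccccc1.[Br-]
Why: Wittig methylenation of the C8 ketone; the basic ylide can only return C9 to the same thermodynamic trans fusion.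

Step 14
Reactants: 22 tert-butyl{[(1R,4E,9S,11R)-4,11-dimethyl-8-methylidenebicyclo[7.2.0]undec-4-en-11-yl]methoxy}diphenylsilane
Product: 23 [(1R,4E,9S,11R)-4,11-dimethyl-8-methylidenebicyclo[7.2.0]undec-4-en-11-yl]methanol
Conditions: Bu4NF, THF, 23 °C
Reagents that add atoms: none
Why: Fluoride cleaves the silyl ether and touches nothing else.

Step 15
Reactants: 23 [(1R,4E,9S,11R)-4,11-dimethyl-8-methylidenebicyclo[7.2.0]undec-4-en-11-yl]methanol
Product: 24 (1R,4E,9S,11R)-4,11-dimethyl-8-methylidenebicyclo[7.2.0]undec-4-ene-11-carbaldehyde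
Conditions: Dess–Martin periodinane, CH2Cl2, 0 to 23 °C
Reagents that add atoms: none
Why: Dess–Martin oxidation of the neopentyl alcohol stops at the aldehyde, which has no α-hydrogen, and leaves both alkenes alone.

Step 16
Reactants: 25 [(2R)-2-methyloxiran-2-yl]methanol
Product: 26 (2S)-2-methyloxirane-2-carbaldehyde
Conditions: Dess–Martin periodinane, CH2Cl2, 0 °C; solution used directly
Reagents that add atoms: none
Why: Dess–Martin oxidation; the stereocentre is quaternary and cannot racemise (the descriptor changes by priority only).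

Step 17
Reactants: 26 (2S)-2-methyloxirane-2-carbaldehyde
Product: 27 (2R)-2-ethynyl-2-methyloxirane
Conditions: dimethyl (1-diazo-2-oxopropyl)phosphonate, K2CO3, MeOH, 0 to 23 °C
Reagents that add atoms: dimethyl (1-diazo-2-oxopropyl)phosphonate, COP(=O)(OC)C(=[N+]=[N-])C(C)=O
Why: Seyferth–Gilbert homologation with the Ohira–Bestmann reagent converts the non-enolisable aldehyde into the terminal alkyne.

Step 18
Reactants: 27 (2R)-2-ethynyl-2-methyloxirane
Product: 28 (2R)-2-hydroxy-2-methylbut-3-yn-1-yl acetate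
Conditions: AcOH (3 equiv), CsOAc (20 mol%), DMF, 50 °C
Reagents that add atoms: acetic acid, CC(=O)O
Why: Acetate opens the epoxide by SN2 attack at the unsubstituted carbon, so the C–O bond at the quaternary centre is never broken and its configuration is kept.

Step 19
Reactants: 24 (1R,4E,9S,11R)-4,11-dimethyl-8-methylidenebicyclo[7.2.0]undec-4-ene-11-carbaldehyde; 28 (2R)-2-hydroxy-2-methylbut-3-yn-1-yl acetate
Product: 31 (2R,3E)-5-[(1R,4E,9S,11R)-4,11-dimethyl-8-methylidenebicyclo[7.2.0]undec-4-en-11-yl]-2-hydroxy-2-methyl-5-oxopent-3-en-1-yl acetate, via aldimine 29 (not isolated), via ketimine 30 (not isolated)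
Conditions: RhCl(PPh3)3 (5 mol%), 2-amino-3-methylpyridine (40 mol%), PhCO2H (10 mol%), 28 (2 equiv), toluene, 80 °C
Reagents that add atoms: none
Why: Proposed new method: chelation-assisted hydroacylation of a 1-alkyne is carried over to an α-quaternary aldehyde and a free tertiary propargylic alcohol; the aminopyridine condenses with 24 to aldimine 29, pyridine-directed insertion of monovalent rhodium into the imine C–H bond gives a five-membered iminoacyl rhodium hydride that cannot lose CO, the alkyne inserts into Rh–H with rhodium on the terminal carbon because the fully substituted propargylic carbon stays away from the crowded metal, syn addition and C–C reductive elimination give the E ketimine 30, and the water from the condensation hydrolyses it to 31 and returns the amine; closest known reaction type: rhodium-catalysed chelation-assisted intermolecular hydroacylation of terminal alkynes and alkenes with simple aldehydes.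

Step 20
Reactants: 31 (2R,3E)-5-[(1R,4E,9S,11R)-4,11-dimethyl-8-methylidenebicyclo[7.2.0]undec-4-en-11-yl]-2-hydroxy-2-methyl-5-oxopent-3-en-1-yl acetate
Product: 32 (2R,3E)-5-[(1R,4R,5R,9S,11R)-4,5-epoxy-4,11-dimethyl-8-methylidenebicyclo[7.2.0]undecan-11-yl]-2-hydroxy-2-methyl-5-oxopent-3-en-1-yl acetate
Conditions: mCPBA (1.05 equiv), CH2Cl2, −20 to 0 °C
Reagents that add atoms: 3-chloroperoxybenzoic acid, OOC(=O)c1cccc(Cl)c1
Why: Prilezhaev epoxidation picks the strained, electron-rich E trisubstituted alkene over the exocyclic methylene and the enone, and syn attack on the exposed face of the main ring conformers, as with caryophyllene itself, gives the 4R,5R epoxide.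

**Compound list**
1 | 5-bromo-2-methylpent-2-ene | CC(C)=CCCBr | starting material
2 | (2E)-5-bromo-2-methylpent-2-en-1-ol | OC/C(C)=C/CCBr | intermediate
3 | {[(2E)-5-bromo-2-methylpent-2-en-1-yl]oxy}(tert-butyl)diphenylsilane | CC(C)(C)[Si](OC/C(C)=C/CCBr)(c1ccccc1)c1ccccc1 | intermediate
4 | acetyl chloride | CC(=O)Cl | starting material
5 | (2R,5R)-2,5-dimethylpyrrolidine (auxiliary) | N1[C@H](C)CC[C@H]1C | starting material
6 | 1-[(2R,5R)-2,5-dimethylpyrrolidin-1-yl]ethan-1-one | CC(=O)N1[C@H](C)CC[C@H]1C | intermediate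
7 | (2R,5R)-1-ethenylidene-2,5-dimethylpyrrolidin-1-ium trifluoromethanesulfonate | C=C=[N+]1[C@H](C)CC[C@H]1C.[O-]S(=O)(=O)C(F)(F)F | intermediate (not isolated)
8 | (2R,5R)-1-[(2S,3R)-2-(2-bromoethyl)-3-({[tert-butyl(diphenyl)silyl]oxy}methyl)-3-methylcyclobutylidene]-2,5-dimethylpyrrolidin-1-ium trifluoromethanesulfonate | BrCC[C@@H]1C(=[N+]2[C@H](C)CC[C@H]2C)C[C@@]1(C)CO[Si](c3ccccc3)(c3ccccc3)C(C)(C)C.[O-]S(=O)(=O)C(F)(F)F | intermediate (not isolated)
9 | (2S,3R)-2-(2-bromoethyl)-3-({[tert-butyl(diphenyl)silyl]oxy}methyl)-3-methylcyclobutan-1-one | BrCC[C@@H]1C(=O)C[C@@]1(C)CO[Si](c2ccccc2)(c2ccccc2)C(C)(C)C | intermediate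
10 | pent-3-yn-1-ol | CC#CCCO | starting material
11 | pent-3-yn-1-yl 4-methylbenzenesulfonate | CC#CCCOS(=O)(=O)c1ccc(C)cc1 | intermediate
12 | (pent-3-yn-1-ylsulfonyl)benzene | CC#CCCS(=O)(=O)c1ccccc1 | intermediate
13 | Cp2Zr(Cl)[(2E)-5-(phenylsulfonyl)pent-2-en-2-yl] | C/C(=C\CCS(=O)(=O)c1ccccc1)[Zr](Cl)(C1C=CC=C1)C1C=CC=C1 | intermediate (not isolated)
14 | {[(3E)-4-iodopent-3-en-1-yl]sulfonyl}benzene | C/C(I)=C\CCS(=O)(=O)c1ccccc1 | intermediate
15 | bromido{2-[(1S,2R)-2-({[tert-butyl(diphenyl)silyl]oxy}methyl)-2-methyl-4-oxocyclobutyl]ethyl}zinc | Br[Zn]CC[C@@H]1C(=O)C[C@@]1(C)CO[Si](c2ccccc2)(c2ccccc2)C(C)(C)C | intermediate (not isolated)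
16 | (2S,3R)-3-({[tert-butyl(diphenyl)silyl]oxy}methyl)-3-methyl-2-[(3E)-3-methyl-6-(phenylsulfonyl)hex-3-en-1-yl]cyclobutan-1-one | C/C(=C\CCS(=O)(=O)c1ccccc1)CC[C@@H]1C(=O)C[C@@]1(C)CO[Si](c2ccccc2)(c2ccccc2)C(C)(C)C | intermediate
17 | tert-butyl({(1R,2S)-3-(methoxymethylidene)-1-methyl-2-[(3E)-3-methyl-6-(phenylsulfonyl)hex-3-en-1-yl]cyclobutyl}methoxy)diphenylsilane (enol ether E/Z mixture) | C/C(=C\CCS(=O)(=O)c1ccccc1)CC[C@@H]1C(=COC)C[C@@]1(C)CO[Si](c2ccccc2)(c2ccccc2)C(C)(C)C | intermediate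
18 | methyl (2R,3R)-3-({[tert-butyl(diphenyl)silyl]oxy}methyl)-3-methyl-2-[(3E)-3-methyl-6-(phenylsulfonyl)hex-3-en-1-yl]cyclobutane-1-carboxylate (both C9 epimers) | C/C(=C\CCS(=O)(=O)c1ccccc1)CC[C@@H]1C(C(=O)OC)C[C@@]1(C)CO[Si](c2ccccc2)(c2ccccc2)C(C)(C)C | intermediate
19 | α-lithio sulfone of 18 | C/C(=C\CC([Li])S(=O)(=O)c1ccccc1)CC[C@@H]1C(C(=O)OC)C[C@@]1(C)CO[Si](c2ccccc2)(c2ccccc2)C(C)(C)C | intermediate (not isolated)
20 | (1R,4E,11R)-11-({[tert-butyl(diphenyl)silyl]oxy}methyl)-4,11-dimethyl-7-(phenylsulfonyl)bicyclo[7.2.0]undec-4-en-8-one (C7 and C9 epimers) | O=C1C(S(=O)(=O)c3ccccc3)C/C=C(C)/CC[C@@H]2C1C[C@@]2(C)CO[Si](c4ccccc4)(c4ccccc4)C(C)(C)C | intermediate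
21 | (1R,4E,9S,11R)-11-({[tert-butyl(diphenyl)silyl]oxy}methyl)-4,11-dimethylbicyclo[7.2.0]undec-4-en-8-one | O=C1CC/C=C(C)/CC[C@@H]2[C@@H]1C[C@@]2(C)CO[Si](c3ccccc3)(c3ccccc3)C(C)(C)C | intermediate
22 | tert-butyl{[(1R,4E,9S,11R)-4,11-dimethyl-8-methylidenebicyclo[7.2.0]undec-4-en-11-yl]methoxy}diphenylsilane | C=C1CC/C=C(C)/CC[C@@H]2[C@@H]1C[C@@]2(C)CO[Si](c3ccccc3)(c3ccccc3)C(C)(C)C | intermediate
23 | [(1R,4E,9S,11R)-4,11-dimethyl-8-methylidenebicyclo[7.2.0]undec-4-en-11-yl]methanol | C=C1CC/C=C(C)/CC[C@@H]2[C@@H]1C[C@@]2(C)CO | intermediate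
24 | (1R,4E,9S,11R)-4,11-dimethyl-8-methylidenebicyclo[7.2.0]undec-4-ene-11-carbaldehyde | C=C1CC/C=C(C)/CC[C@@H]2[C@@H]1C[C@@]2(C)C=O | intermediate
25 | [(2R)-2-methyloxiran-2-yl]methanol | OC[C@@]1(C)OC1 | starting material
26 | (2S)-2-methyloxirane-2-carbaldehyde | O=C[C@@]1(C)OC1 | intermediate
27 | (2R)-2-ethynyl-2-methyloxirane | C#C[C@@]1(C)OC1 | intermediate
28 | (2R)-2-hydroxy-2-methylbut-3-yn-1-yl acetate | C#C[C@@](C)(O)COC(C)=O | intermediate
29 | (E)-1-[(1R,4E,9S,11R)-4,11-dimethyl-8-methylidenebicyclo[7.2.0]undec-4-en-11-yl]-N-(3-methylpyridin-2-yl)methanimine | C=C1CC/C=C(C)/CC[C@@H]2[C@@H]1C[C@@]2(C)/C=N/c3ncccc3C | intermediate (not isolated)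
30 | (2R,3E)-5-[(1R,4E,9S,11R)-4,11-dimethyl-8-methylidenebicyclo[7.2.0]undec-4-en-11-yl]-2-hydroxy-2-methyl-5-[(3-methylpyridin-2-yl)imino]pent-3-en-1-yl acetate | C=C1CC/C=C(C)/CC[C@@H]2[C@@H]1C[C@@]2(C)C(=Nc3ncccc3C)/C=C/[C@@](C)(O)COC(C)=O | intermediate (not isolated)
31 | (2R,3E)-5-[(1R,4E,9S,11R)-4,11-dimethyl-8-methylidenebicyclo[7.2.0]undec-4-en-11-yl]-2-hydroxy-2-methyl-5-oxopent-3-en-1-yl acetate | C=C1CC/C=C(C)/CC[C@@H]2[C@@H]1C[C@@]2(C)C(=O)/C=C/[C@@](C)(O)COC(C)=O | intermediate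
32 | (2R,3E)-5-[(1R,4R,5R,9S,11R)-4,5-epoxy-4,11-dimethyl-8-methylidenebicyclo[7.2.0]undecan-11-yl]-2-hydroxy-2-methyl-5-oxopent-3-en-1-yl acetate | C=C1CC[C@H]2O[C@]2(C)CC[C@@H]2[C@@H]1C[C@@]2(C)C(=O)/C=C/[C@@](C)(O)COC(C)=O | target

**Totals**
Total step count: 20.
Longest linear sequence: 13 steps (1, 2, 4, 8 to 15, 19, 20; the branch 5 to 7 that joins at step 8 is equally long), which is 65% of the total.

**Three steps most likely to fail**

Step 4 (auxiliary-controlled [2+2]). The allylic silyl ether lowers the nucleophilicity of the alkene, the enantioselectivity on an acyclic E trisubstituted alkene is not established, and C1 sits next to the iminium carbon. Fallback, from 3 back to 9: cycloaddition of 3 with dichloroketene (Cl3CCOCl, Zn/Cu, Et2O) has the same regiochemistry and keeps the alkene geometry, and gives the racemic dichlorocyclobutanone F1. Zn in AcOH at 23 °C removes both chlorines to give the racemic cyclobutanone F2. Preparative chromatography on a chiral stationary phase then delivers 9.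

Step 11 (nine-membered ring closure). Deprotonation of the ester at C9 and oligomerisation compete with the strained medium-ring closure. Fallback, from 16 back to 20: reductive cyanation of 16 with TsCH2NC, KOtBu, DME/EtOH gives the cyclobutanecarbonitrile F3, a C8 electrophile with no leaving group. LiN(iPr)2 at high dilution adds the sulfonyl carbanion to the nitrile (Thorpe-type closure) to give the cyclic sulfonyl ketimine F4. Aqueous HCl hydrolyses it to 20.

Step 19 (the proposed new hydroacylation). Imine formation at the neopentyl aldehyde may be slow, the 1,3-cis exocyclic methylene could insert intramolecularly, and a rhodium hydride could isomerise the strained E alkene. Fallback with known chemistry, from 28 and 24 back to 31: Bu3SnH with PdCl2(PPh3)2 (cat.) in THF adds to 28 to give the E vinylstannane F5. I2 converts it into the E vinyl iodide F6. Nozaki–Hiyama–Kishi coupling of F6 with 24 (CrCl2, NiCl2 cat., DMSO) gives the allylic alcohol F7 as both carbinol epimers. Dess–Martin periodinane oxidises F7 to 31.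

**Further compounds**
F1 | step 4 | rac-(3R*,4S*)-4-(2-bromoethyl)-3-({[tert-butyl(diphenyl)silyl]oxy}methyl)-2,2-dichloro-3-methylcyclobutan-1-one | BrCC[C@@H]1C(=O)C(Cl)(Cl)[C@@]1(C)CO[Si](c2ccccc2)(c2ccccc2)C(C)(C)C.BrCC[C@H]1C(=O)C(Cl)(Cl)[C@]1(C)CO[Si](c2ccccc2)(c2ccccc2)C(C)(C)C
F2 | step 4 | racemic 2-(2-bromoethyl)-3-({[tert-butyl(diphenyl)silyl]oxy}methyl)-3-methylcyclobutan-1-one (9 and its enantiomer) | BrCC[C@@H]1C(=O)C[C@@]1(C)CO[Si](c2ccccc2)(c2ccccc2)C(C)(C)C.BrCC[C@H]1C(=O)C[C@]1(C)CO[Si](c2ccccc2)(c2ccccc2)C(C)(C)C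
F3 | step 11 | (2R,3R)-3-({[tert-butyl(diphenyl)silyl]oxy}methyl)-3-methyl-2-[(3E)-3-methyl-6-(phenylsulfonyl)hex-3-en-1-yl]cyclobutane-1-carbonitrile (both C9 epimers) | C/C(=C\CCS(=O)(=O)c1ccccc1)CC[C@@H]1C(C#N)C[C@@]1(C)CO[Si](c2ccccc2)(c2ccccc2)C(C)(C)C
F4 | step 11 | (1R,4E,11R)-11-({[tert-butyl(diphenyl)silyl]oxy}methyl)-4,11-dimethyl-7-(phenylsulfonyl)bicyclo[7.2.0]undec-4-en-8-imine (C7 and C9 epimers) | N=C1C(S(=O)(=O)c3ccccc3)C/C=C(C)/CC[C@@H]2C1C[C@@]2(C)CO[Si](c4ccccc4)(c4ccccc4)C(C)(C)C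
F5 | step 19 | (2R,3E)-2-hydroxy-2-methyl-4-(tributylstannyl)but-3-en-1-yl acetate | CCCC[Sn](CCCC)(CCCC)/C=C/[C@@](C)(O)COC(C)=O
F6 | step 19 | (2R,3E)-2-hydroxy-4-iodo-2-methylbut-3-en-1-yl acetate | I/C=C/[C@@](C)(O)COC(C)=O
F7 | step 19 | (2R,3E)-5-[(1R,4E,9S,11R)-4,11-dimethyl-8-methylidenebicyclo[7.2.0]undec-4-en-11-yl]-2,5-dihydroxy-2-methylpent-3-en-1-yl acetate (both C5 epimers) | C=C1CC/C=C(C)/CC[C@@H]2[C@@H]1C[C@@]2(C)C(O)/C=C/[C@@](C)(O)COC(C)=O
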